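**Retrosynthetic overview**
- Last bond C5–C1′: the C15 chain and the C12 phenol 6,8-dihydroxy-3,5,7-trimethylisocoumarin are joined at the quaternary carbon by a palladium-catalysed asymmetric dearomative farnesylation, which sets C5 and turns the benzenoid ring into the dienone ring.
- The carbocycle C4a–C5–C6–C7–C8–C8a is not assembled as a six-membered ring. It grows from the four-membered ring C5–C6–C7–C8 of 3-ethoxy-2,4-dimethylcyclobutenone by insertion of C8a=C4a (C3=C4 of a 4-methoxy-6-methyl-2-pyranone) into the C5–C8 bond, forming C8–C8a and C5–C4a.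
- Enabling feature: C6 and C8 both carry oxygen and flank C7–Me, with C5–Me next to C6, which is the substitution pattern of the methylketene/ethoxypropyne [2+2] adduct. C4a is the β-carbon of the unsaturated lactone (C1=O, C8a=C4a), so in the pyranone it can carry a methoxy leaving group and accept C5, while C8a (marked by bromine) is the nucleophile toward C8.
- Ring order: pyranone ring (bought), cyclobutenone ring (step 1), six-membered carbocycle by ring expansion with aromatisation (step 3), de-ethylation, dearomatisation at C5 (step 6). The acid-sensitive triene enters only in the last step.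

Key step: step 3

Assumption: 1-ethoxyprop-1-yne, 4-methoxy-6-methyl-2H-pyran-2-one and (2E,6E)-farnesol are taken as commercial, and the ligand antipode written in step 6 is assumed to give the (5S) product; if the sense of induction is the opposite, the (1S,2S) ligand is used.

**Step 1**
Reactants: 1 1-ethoxyprop-1-yne (two molecules)
Product: 3 rac-3-ethoxy-2,4-dimethylcyclobut-2-en-1-one, via methylketene 2 (not isolated)
Conditions: toluene, sealed tube, 115 °C
Reagents that add atoms: none
Why: Retro-ene loss of ethylene from one molecule of the ethyl alkynyl ether should give methylketene, which undergoes regioselective [2+2] cycloaddition with a second molecule (ketene carbonyl carbon to the methyl-bearing alkyne carbon), the classical thermolysis route to 3-alkoxycyclobutenones; the C4 stereocentre forms racemic and is erased in step 3.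

**Step 2**
Reactants: 4 4-methoxy-6-methyl-2H-pyran-2-one
Product: 5 3-bromo-4-methoxy-6-methyl-2H-pyran-2-one
Conditions: NBS, MeCN, 0 °C → rt, dark
Reagents that add atoms: N-bromosuccinimide, O=C1CCC(=O)N1Br
Why: Electrophilic bromination should occur at C3, the enol-ether β-carbon between the methoxy group and the lactone carbonyl, the most nucleophilic position of a 4-alkoxy-2-pyranone.

**Step 3**
Reactants: 5 3-bromo-4-methoxy-6-methyl-2H-pyran-2-one; 3 rac-3-ethoxy-2,4-dimethylcyclobut-2-en-1-one
Product: 11 6-ethoxy-8-hydroxy-3,5,7-trimethyl-1H-isochromen-1-one, via pyranonyl Grignard reagent 6 (not isolated), via cyclobutenolate 7 (not isolated), via dienolate 8 (not isolated), via methoxy adduct 9 (not isolated), via dienone 10 (not isolated)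
Conditions: i-PrMgCl·LiCl, THF, −40 °C; then LaCl3·2LiCl and 3, −40 → 0 °C; then 60 °C; aq NH4Cl
Reagents that add atoms: none
Why: Bromine–magnesium exchange on 5 should give the 3-pyranonyl Grignard reagent 6, which adds 1,2 to the strained carbonyl of 3 (C8–C8a bond) to give cyclobutenolate 7; the oxido group accelerates conrotatory 4π opening of the C5–C8 bond and rotates outward, so the pyranone turns inward and dienolate 8 has the pyranone cis to C6, held by magnesium chelation between the C8 oxygen and the lactone carbonyl. The six-membered ring is then closed by disrotatory 6π-electrocyclisation of the C5=C6–C7=C8–C8a=C4a triene (equivalently a 6-endo-trig vinylogous Michael addition, C5–C4a bond) to give 9, β-elimination of methoxide from C4a restores the pyranone (10), and the methoxide removes the C5 proton to give the aromatic phenoxide of 11. The closest known reaction type is the addition of alkenyl- or aryl-metal reagents to cyclobutenones and benzocyclobutenones followed by alkoxide-accelerated electrocyclic ring opening and 6π ring closure to cyclohexadienols, phenols and naphthols. No stereocentre remains: the C5 centre of racemic 3 and the transient C4a centre of 9 are erased, and C5 of the target is set in step 6 by the chiral palladium catalyst. The step needs 1,2- over conjugate addition (favoured by LaCl3·2LiCl and the hard vinylogous-ester carbonyl), the stated torquoselectivity (the strong outward preference of the oxido group) and a single annulation regiochemistry (the methoxy leaving group marks C4a and the bromine marks C8a).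

**Step 4**
Reactants: 11 6-ethoxy-8-hydroxy-3,5,7-trimethyl-1H-isochromen-1-one
Product: 12 6,8-dihydroxy-3,5,7-trimethyl-1H-isochromen-1-one
Conditions: BBr3, CH2Cl2, −78 °C → rt; then H2O
Reagents that add atoms: none
Why: Lewis-acid dealkylation of the di-ortho-substituted aryl ethyl ether through its aryloxyborane should free the 6-OH, a standard operation on alkoxyisocoumarins that the lactone tolerates.

**Step 5**
Reactants: 13 (2E,6E)-farnesol
Product: 14 methyl (2E,6E)-3,7,11-trimethyldodeca-2,6,10-trien-1-yl carbonate
Conditions: ClCO2Me, pyridine, CH2Cl2, 0 °C → rt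
Reagents that add atoms: methyl chloroformate, COC(=O)Cl
Why: O-acylation of the primary allylic alcohol under basic conditions should give the carbonate without allylic transposition or change of alkene geometry.

**Step 6**
Reactants: 12 6,8-dihydroxy-3,5,7-trimethyl-1H-isochromen-1-one; 14 methyl (2E,6E)-3,7,11-trimethyldodeca-2,6,10-trien-1-yl carbonate
Product: 15 (5S)-8-hydroxy-3,5,7-trimethyl-5-[(2E,6E)-3,7,11-trimethyldodeca-2,6,10-trien-1-yl]-1H-isochromene-1,6(5H)-dione
Conditions: Pd2(dba)3·CHCl3 (cat.), (1R,2R)-N,N'-bis[2-(diphenylphosphanyl)benzoyl]cyclohexane-1,2-diamine (cat.), 1,4-dioxane, rt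
Reagents that add atoms: none
Why: Proposed new method: a Tsuji–Trost-type asymmetric allylic alkylation in which zerovalent palladium ionises 14 to a cationic η3-farnesyl complex of divalent palladium, CO2 and methoxide; methoxide deprotonates the more acidic 6-OH of 12 (vinylogous to the lactone carbonyl) and the soft phenoxide attacks the unsubstituted allyl terminus from outside the metal through C5 (ortho to O6), the chiral pocket of the diphosphine differentiating the two faces of the flat nucleophile so that the quaternary centre forms as (5S), while O-farnesylation is reversible under the catalyst and the C5 adduct keeps the O8–H···O=C1 hydrogen bond; the closest known reaction types are the palladium-catalysed asymmetric allylic dearomatisation of 1,3-disubstituted 2-naphthols, the linear-selective asymmetric prenylation and geranylation of 3-substituted oxindoles and indoles, and the racemic base-mediated C-farnesylation of 3,5-dimethylorsellinates at the corresponding ring carbon.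

**Compound list**
1 | 1-ethoxyprop-1-yne | CCOC#CC | starting material
2 | methylketene (formed in situ) | CC=C=O | intermediate
3 | rac-3-ethoxy-2,4-dimethylcyclobut-2-en-1-one | CCOC1=C(C)C(=O)C1C | intermediate
4 | 4-methoxy-6-methyl-2H-pyran-2-one | COc1cc(C)oc(=O)c1 | starting material
5 | 3-bromo-4-methoxy-6-methyl-2H-pyran-2-one | COc1cc(C)oc(=O)c1Br | intermediate
6 | (4-methoxy-6-methyl-2-oxo-2H-pyran-3-yl)magnesium chloride (formed in situ) | COc1cc(C)oc(=O)c1[Mg]Cl | intermediate
7 | chloromagnesium 3-ethoxy-1-(4-methoxy-6-methyl-2-oxo-2H-pyran-3-yl)-2,4-dimethylcyclobut-2-en-1-olate (racemic diastereomer mixture, formed in situ) | CCOC1=C(C)C(O[Mg]Cl)(c2c(OC)cc(C)oc2=O)C1C | intermediate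
8 | chloromagnesium (1E)-3-ethoxy-1-(4-methoxy-6-methyl-2-oxo-2H-pyran-3-yl)-2-methylpenta-1,3-dien-1-olate (pyranone cis to C3 of the chain, formed in situ) | CC=C(OCC)/C(C)=C(/O[Mg]Cl)c1c(OC)cc(C)oc1=O | intermediate
9 | chloromagnesium 6-ethoxy-4a-methoxy-3,5,7-trimethyl-1-oxo-4a,5-dihydro-1H-isochromen-8-olate (racemic, formed in situ) | CCOC1=C(C)C(O[Mg]Cl)=C2C(=O)OC(C)=CC2(OC)C1C | intermediate
10 | rac-6-ethoxy-3,5,7-trimethyl-1H-isochromene-1,8(5H)-dione (formed in situ) | CCOC1=C(C)C(=O)c2c(cc(C)oc2=O)C1C | intermediate
11 | 6-ethoxy-8-hydroxy-3,5,7-trimethyl-1H-isochromen-1-one | CCOc1c(C)c(O)c2c(c1C)cc(C)oc2=O | intermediate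
12 | 6,8-dihydroxy-3,5,7-trimethyl-1H-isochromen-1-one | Cc1cc2c(C)c(O)c(C)c(O)c2c(=O)o1 | intermediate
13 | (2E,6E)-3,7,11-trimethyldodeca-2,6,10-trien-1-ol ((2E,6E)-farnesol) | CC(C)=CCC/C(C)=C/CC/C(C)=C/CO | starting material
14 | methyl (2E,6E)-3,7,11-trimethyldodeca-2,6,10-trien-1-yl carbonate | CC(C)=CCC/C(C)=C/CC/C(C)=C/COC(=O)OC | intermediate
15 | (5S)-8-hydroxy-3,5,7-trimethyl-5-[(2E,6E)-3,7,11-trimethyldodeca-2,6,10-trien-1-yl]-1H-isochromene-1,6(5H)-dione | CC(C)=CCC/C(C)=C/CC/C(C)=C/C[C@]1(C)C(=O)C(C)=C(O)c2c1cc(C)oc2=O | target

Total step count: 6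
Longest linear sequence: 4 steps (step 1, step 3, step 4, step 6)

**Steps most likely to fail**

Step 6 (proposed new method). The catalyst may discriminate the two faces of the flat phenoxide poorly, the allyl complex may be captured through C7 or O6 or at its substituted terminus, or the 2E geometry may erode by syn/anti exchange. The fallback sets out from 12 and uses known chemistry: deprotonation with LiN(SiMe3)2 in THF at 0 °C and alkylative dearomatisation with commercial (2E,6E)-farnesyl bromide, as established for dimethylorsellinates, should give racemic 8-hydroxy-3,5,7-trimethyl-5-[(2E,6E)-3,7,11-trimethyldodeca-2,6,10-trien-1-yl]-1H-isochromene-1,6(5H)-dione F1. Its enantiomers are then separated by chromatography on a chiral stationary phase (amylose tris(3,5-dimethylphenylcarbamate)); the (5R)-enantiomer F2 is set aside and the route is rejoined at 15.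

Step 3. The bromine–magnesium exchange may be incomplete, the Grignard reagent may be quenched by proton transfer from the ring methyl group or attack the lactone, or the cyclobutenolate may open without ring closure. The fallback sets out from 3 and builds the same two bonds stepwise without an organometallic reagent. Heating 3 in toluene at 100 °C with commercial 4-hydroxy-6-methyl-2H-pyran-2-one should open the same C5–C8 bond electrocyclically to 3-ethoxy-2-methylpenta-1,3-dien-1-one F3, which is trapped by the acidic enol as 6-methyl-2-oxo-2H-pyran-4-yl 3-ethoxy-2-methylpent-3-enoate F4. A DMAP-catalysed Fries-type O-to-C acyl shift should give 3-(3-ethoxy-2-methylpent-3-enoyl)-4-hydroxy-6-methyl-2H-pyran-2-one F5 (C8–C8a bond). Tf2O and 2,6-lutidine then give 3-(3-ethoxy-2-methylpent-3-enoyl)-6-methyl-2-oxo-2H-pyran-4-yl trifluoromethanesulfonate F6, whose enol ether carbon closes onto C4a by addition–elimination and aromatises; the route is rejoined at 11.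

Step 1. Methylketene may oligomerise faster than it is captured by the alkyne, and the product may be lost thermally. The fallback sets out from 2, generated instead by pyrolysis of propanoic anhydride and left to dimerise in the absence of amine. The acidic dimer 3-hydroxy-2,4-dimethylcyclobut-2-en-1-one F7 is extracted into aqueous NaHCO3 and O-ethylated with triethyl orthoformate and ethanol (cat. TsOH), which should give the single constitutional isomer because the enol is symmetric; the route is rejoined at 3.

**Further compounds**
F1 | step 6 | racemic 8-hydroxy-3,5,7-trimethyl-5-[(2E,6E)-3,7,11-trimethyldodeca-2,6,10-trien-1-yl]-1H-isochromene-1,6(5H)-dione | CC(C)=CCC/C(C)=C/CC/C(C)=C/CC1(C)C(=O)C(C)=C(O)c2c1cc(C)oc2=O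
F2 | step 6 | (5R)-8-hydroxy-3,5,7-trimethyl-5-[(2E,6E)-3,7,11-trimethyldodeca-2,6,10-trien-1-yl]-1H-isochromene-1,6(5H)-dione | CC(C)=CCC/C(C)=C/CC/C(C)=C/C[C@@]1(C)C(=O)C(C)=C(O)c2c1cc(C)oc2=O
F3 | step 3 | 3-ethoxy-2-methylpenta-1,3-dien-1-one | CC=C(OCC)C(C)=C=O
F4 | step 3 | 6-methyl-2-oxo-2H-pyran-4-yl 3-ethoxy-2-methylpent-3-enoate | CCOC(=CC)C(C)C(=O)Oc1cc(C)oc(=O)c1
F5 | step 3 | 3-(3-ethoxy-2-methylpent-3-enoyl)-4-hydroxy-6-methyl-2H-pyran-2-one | CCOC(=CC)C(C)C(=O)c1c(O)cc(C)oc1=O
F6 | step 3 | 3-(3-ethoxy-2-methylpent-3-enoyl)-6-methyl-2-oxo-2H-pyran-4-yl trifluoromethanesulfonate | CCOC(=CC)C(C)C(=O)c1c(OS(=O)(=O)C(F)(F)F)cc(C)oc1=O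
F7 | step 1 | 3-hydroxy-2,4-dimethylcyclobut-2-en-1-one | CC1C(O)=C(C)C1=O
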